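A reading of 1.22 h⁻¹ came from the cedar run at 50 °C, between 0.250 h and 2.00 h, while target stood near 15%. It is the isomer of the product gained per hour for each unit of target standing, my drain constant.

| flask | starting material | partner | second substrate | temperature | remark | time |
|---|---|---|---|---|---|---|
| cedar | 20 mM | 1.2 equiv | 2 equiv | 50 °C | run made earlier |  |
| north | 20 mM | 0.800 equiv | 2.00 equiv | 50 °C |  | 12 h |
| east | 20 mM | 0.800 equiv | 2.00 equiv |  | at 20 °C until 6.0 h, from then on at 80 °C | 12 h |
| south-west | 20 mM | 0.800 equiv | 2.00 equiv | 80 °C |  | 12 h |
| north-west | 20 mM | 0.800 equiv | 2.00 equiv | 20 °C |  | 12 h |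

cedar run (percent of the starting material charged)

| time / h | target / % | isomer of the product / % | starting material / % |
|---|---|---|---|
| 0.250 | 15 | 2 | 82 |
| 0.500 | 15 | 11 | 75 |
| 1.00 | 15 | 18 | 65 |
| 2.00 | 13 | 34 | 54 |
| 4.00 | 4 | 48 | 47 |

(readings scatter by 2 percentage points)

- the numbers in the tables scatter by 2 percentage points (one standard deviation)
- what may be going on: starting material + partner <-> target; target <-> isomer of the product; second substrate + partner <-> second product
- the earlier runs do not show what temperature does; that part of a forecast is a guess

- the flask with the highest share of target in all that became target or isomer of the product ("all alike" if they lie within 1.5 percentage points) (north / east / south-west / north-west / all alike)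
- share of target in all that became target or isomer of the product, north
- share of target in all that became target or isomer of the product, east
- share of target in all that became target or isomer of the product, south-west
- share of target in all that became target or isomer of the product, north-west

North ran 12 h, which is 14.6 drain times of 0.820 h each, so I expected a low share there. I guessed east and south-west the same way, since the cedar run shows nothing of temperature. For north-west I took a slowdown of 20, also a guess, which made the drain constant 0.0610 h⁻¹. Assuming for my estimate that target climbed evenly over 12 h, I reckoned isomer over target at 0.366, a share of 73.2%.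

The forecast gave 3% for north, 3% for east, 3% for south-west and 50% for north-west, a figure below my own. Its ranking agreed with mine: “North-west should therefore keep the most target.”

The flasks gave 5.23% in north, 0.875% in east, 0.834% in south-west and 84.1% in north-west, so north-west led, and the forecast stood 34 percentage points low there.

    starting material + partner ⇌ target (K = 170 M⁻¹, k = 5.00 M⁻¹ h⁻¹, Ea = 51.0 kJ mol⁻¹, ΔH = −6.00 kJ mol⁻¹)
    target ⇌ isomer of the product (K = 2.80, k = 0.0220 h⁻¹, Ea = 109 kJ mol⁻¹, ΔH = 54.0 kJ mol⁻¹)
    second substrate + partner ⇌ second product (K = 1200 M⁻¹, k = 1.30 M⁻¹ h⁻¹, Ea = 68.0 kJ mol⁻¹, ΔH = −35.0 kJ mol⁻¹)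
    (constants at 20 °C)

The north-west share of 84.1% was kinetic control, not thermodynamic control: left until 120 h, that flask stood at 25.2%. Its isomer rose from 1.94% at 6.00 h to 5.28% at 12.0 h, with target between 23.8% and 28.0%. So its drain constant read 0.0215 h⁻¹, which is 56.7 times below the cedar reading. East sat at 20 °C until 6.0 h and held 1.94% of isomer at the change, which at this constant means a mean target of 15.0% over those hours, below the 23.8% of target that east held at the change.

The numbers in the tables are simulated from invented constants; noise was put on by code.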